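**Strategy.** The target is two 4-hydroxy-2-pyrones bridged by CH2: one carries a (3R,4R)-3,8-dihydroxy-3-phenyl-1-tetralone, the other its dehydrated, achiral naphthalene form. The route rests on reading C2–C3(OH)Ph of the tetralone carbocycle as acetophenone placed between the aryl carbonyl carbon C1 and the C4–H that arene and pyrone C6 both acidify. A double aldol annulation of lithiated acetophenone with an ortho-(pyranylmethyl)benzaldehyde closes this ring, forming C1–C2 and C3–C4 in one flask as a racemic 1,3-cis-diol. Oxidative kinetic resolution gives the enantiopure tetralone; part of it is aromatised to the naphthalene half, and a pyrone Mannich base joins the halves.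

Key step: step 5

Remark on the chemistry: C1–C8a denote the tetralone atoms (C1 carbonyl, C3 carbinol, C4 pyranyl-bearing carbon). The target is (3R,4R), with the 3-hydroxyl trans to the 4-pyranyl group. The racemic diol of the key step is drawn as the enantiomer that leads on to the target. The enantiomer of this diol that the resolution leaves unoxidised is separated and not carried forward. The naphthalene half is taken from the resolved tetralone, whose stereocentres are erased on aromatisation.

**Step 1**
Reactants: 1 4-hydroxy-6-methyl-2H-pyran-2-one; 2 benzyl alcohol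
Product: 3 4-(benzyloxy)-6-methyl-2H-pyran-2-one
Conditions: PPh3, diisopropyl azodicarboxylate, THF, 0 → 25 °C
Reagents that add atoms: benzyl alcohol, OCc1ccccc1
Why: Mitsunobu O-alkylation of the acidic 4-hydroxyl should give the 4-benzyl ether cleanly, avoiding the C3-benzylation that can compete when the pyronate is alkylated with benzyl halides.

**Step 2**
Reactants: 4 2-bromo-6-hydroxybenzaldehyde; 5 benzyl bromide
Product: 6 2-(benzyloxy)-6-bromobenzaldehyde
Conditions: K2CO3, DMF, 25 °C
Reagents that add atoms: benzyl bromide, BrCc1ccccc1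
Why: Williamson etherification of the phenoxide protects the future C8 hydroxyl with a group that survives strong base and is removed by neutral hydrogenolysis or by a Lewis acid.

**Step 3**
Reactants: 6 2-(benzyloxy)-6-bromobenzaldehyde; 7 trimethyl orthoformate
Product: 8 1-(benzyloxy)-3-bromo-2-(dimethoxymethyl)benzene
Conditions: TsOH·H2O (cat.), MeOH, 25 °C
Reagents that add atoms: trimethyl orthoformate, COC(OC)OC
Why: Acid-catalysed acetalisation masks the aldehyde against the zinc dienolate used in the next step.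

**Step 4**
Reactants: 3 4-(benzyloxy)-6-methyl-2H-pyran-2-one; 8 1-(benzyloxy)-3-bromo-2-(dimethoxymethyl)benzene
Product: 12 2-(benzyloxy)-6-{[4-(benzyloxy)-2-oxo-2H-pyran-6-yl]methyl}benzaldehyde, via lithium dienolate 9 (not isolated), via pyranylmethylzinc chloride 10 (not isolated), via dimethyl acetal 11 (not isolated)
Conditions: LiN(i-Pr)2, THF, −78 °C; ZnCl2, −78 → 25 °C; 8, Pd2(dba)3 (cat.), XPhos (2-dicyclohexylphosphino-2′,4′,6′-triisopropylbiphenyl, cat.), 60 °C; then 1 M HCl, THF, 25 °C
Reagents that add atoms: water, O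
Why: Lithiation of the 6-methyl group of a 4-alkoxy-2-pyrone, transmetalation to zinc and Negishi coupling (the vinylogous counterpart of the palladium-catalysed arylation of zinc ester enolates) should arylate the exocyclic carbon, since reductive elimination there keeps the pyrone intact and the weakly basic zinc species limits double arylation; the acidic work-up cleaves the acetal.

**Step 5**
Reactants: 12 2-(benzyloxy)-6-{[4-(benzyloxy)-2-oxo-2H-pyran-6-yl]methyl}benzaldehyde; 13 acetophenone
Product: 16 rac-(1S,3R,4R)-8-(benzyloxy)-4-[4-(benzyloxy)-2-oxo-2H-pyran-6-yl]-3-phenyl-1,2,3,4-tetrahydronaphthalene-1,3-diol, via lithium 1-phenylethenolate 14 (not isolated), via lithium aldolate 15 (not isolated)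
Conditions: 13, LiN(SiMe3)2 (1.05 equiv), THF, −78 °C; add 12, −78 °C; then LiN(SiMe3)2 (1.3 equiv), −78 → −40 °C; AcOH, −78 °C
Reagents that add atoms: acetophenone, CC(=O)c1ccccc1
Why: Enolate 14 adds to the aldehyde of 12 (C1–C2) to give aldolate 15, in which lithium bridges the new alkoxide and the phenyl ketone; the second portion of base then removes the C4–H, which is acidified by the arene and, vinylogously through pyrone C6, by the lactone carbonyl, and the dienolate closes onto the chelated ketone (C3–C4). The closest known reaction types are the ketone-enolate aldol addition and the addition of C6-lithiomethyl 4-alkoxy-2-pyrones to ketones, run here in sequence as a formal [4+2] double-aldol annulation. The carbocycle closes in a 6-(enolexo)-exo-trig mode. C1 forms without facial control (hence the racemate) and serves only as a relay centre: the lithium bridge holds the C1 and C3 oxygens syn-diaxial on the forming half-chair, which puts phenyl equatorial at C3. At C4 the pyranyl group should go pseudoaxial to avoid the peri hydrogen H5, and an axial substituent at C4 is necessarily anti to the axial, lithium-bound C3 oxygen, which gives the 1,3-cis-diol with the 3-hydroxyl trans to the pyranyl group. The step needs carbonyl addition before C4–H deprotonation (secured by adding 12 to a stoichiometric enolate at −78 °C before the second base) and deprotonation at C4 rather than C2 (C4–H is the most acidic C–H of 15, and a C2 enolate can return by proton transfer); ring closure also removes the ketone that a retro-aldol of the first adduct would need.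

**Step 6**
Reactants: 16 rac-(1S,3R,4R)-8-(benzyloxy)-4-[4-(benzyloxy)-2-oxo-2H-pyran-6-yl]-3-phenyl-1,2,3,4-tetrahydronaphthalene-1,3-diol
Product: 17 (3R,4R)-8-(benzyloxy)-4-[4-(benzyloxy)-2-oxo-2H-pyran-6-yl]-3-hydroxy-3-phenyl-3,4-dihydronaphthalen-1(2H)-one
Conditions: Ru[(S,S)-TsNCH(Ph)CH(Ph)NH](p-cymene) (cat.), acetone, 25 °C, stopped near half conversion
Reagents that add atoms: none
Why: Noyori-type oxidative kinetic resolution by asymmetric transfer dehydrogenation, in which the (S,S) catalyst should dehydrogenate the (1S)-carbinol of diastereomerically pure 16 (the sense known for 1-tetralol) to the (3R,4R)-ketone while the tertiary C3 alcohol is inert and the (1R,3S,4S)-enantiomer is left unchanged and removed by chromatography, which fixes the absolute configuration of C3 and C4.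

**Step 7**
Reactants: 17 (3R,4R)-8-(benzyloxy)-4-[4-(benzyloxy)-2-oxo-2H-pyran-6-yl]-3-hydroxy-3-phenyl-3,4-dihydronaphthalen-1(2H)-one
Product: 18 (3R,4R)-3,8-dihydroxy-4-(4-hydroxy-2-oxo-2H-pyran-6-yl)-3-phenyl-3,4-dihydronaphthalen-1(2H)-one
Conditions: H2 (1 atm), Pd/C, EtOAc, 25 °C
Reagents that add atoms: none
Why: Neutral hydrogenolysis cleaves the aryl and pyranyl benzyl ethers under conditions that should spare the tertiary benzylic alcohol, the aryl ketone and the pyrone, and that avoid the acid or base that would dehydrate or retro-aldolise the β-hydroxy ketone.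

**Step 8**
Reactants: 17 (3R,4R)-8-(benzyloxy)-4-[4-(benzyloxy)-2-oxo-2H-pyran-6-yl]-3-hydroxy-3-phenyl-3,4-dihydronaphthalen-1(2H)-one
Product: 19 6-(4,5-dihydroxy-2-phenylnaphthalen-1-yl)-4-hydroxy-2H-pyran-2-one
Conditions: BCl3, pentamethylbenzene, CH2Cl2, −78 → 0 °C; then MeOH, 25 °C
Reagents that add atoms: none
Why: Lewis-acid benzyl ether cleavage with a cation scavenger removes both benzyl groups, and the same acid should ionise the tertiary benzylic β-hydroxyl so that loss of water and tautomerisation of the resulting 4H-naphthalen-1-one give the 1-naphthol in a dehydrative aromatisation that erases both stereocentres, which is why a second portion of 17 can serve as the source of the achiral half.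

**Step 9**
Reactants: 18 (3R,4R)-3,8-dihydroxy-4-(4-hydroxy-2-oxo-2H-pyran-6-yl)-3-phenyl-3,4-dihydronaphthalen-1(2H)-one; 19 6-(4,5-dihydroxy-2-phenylnaphthalen-1-yl)-4-hydroxy-2H-pyran-2-one; 20 N,N-dimethylmethyleneiminium iodide
Product: 22 wailupemycin I, via Mannich base 21 (not isolated)
Conditions: 18, 20, MeCN, 0 °C; then 19, Et3N (1.2 equiv), 45 °C
Reagents that add atoms: N,N-dimethylmethyleneiminium iodide, C=[N+](C)C.[I-]
Why: Mannich reaction at the nucleophilic pyrone C3 of 18 (its ketone-chelated phenol is unreactive), then base-induced loss of dimethylamine from 21 gives a pyrone methide that C3 of the pyronate of 19 should trap by Michael addition, as 4-hydroxycoumarin Mannich bases do in forming unsymmetrical methylene-bridged dimers; no stereocentre is touched.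

**Compound list**
1 | 4-hydroxy-6-methyl-2H-pyran-2-one | Cc1cc(O)cc(=O)o1 | starting material
2 | benzyl alcohol | OCc1ccccc1 | starting material
3 | 4-(benzyloxy)-6-methyl-2H-pyran-2-one | Cc1cc(OCc2ccccc2)cc(=O)o1 | intermediate
4 | 2-bromo-6-hydroxybenzaldehyde | O=Cc1c(O)cccc1Br | starting material
5 | benzyl bromide | BrCc1ccccc1 | starting material
6 | 2-(benzyloxy)-6-bromobenzaldehyde | O=Cc1c(OCc2ccccc2)cccc1Br | intermediate
7 | trimethyl orthoformate | COC(OC)OC | starting material
8 | 1-(benzyloxy)-3-bromo-2-(dimethoxymethyl)benzene | COC(OC)c1c(OCc2ccccc2)cccc1Br | intermediate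
9 | [4-(benzyloxy)-2-oxo-2H-pyran-6-yl]methyllithium (lithium dienolate, drawn C-bound; not isolated) | [Li]Cc1cc(OCc2ccccc2)cc(=O)o1 | intermediate
10 | {[4-(benzyloxy)-2-oxo-2H-pyran-6-yl]methyl}zinc chloride (not isolated) | Cl[Zn]Cc1cc(OCc2ccccc2)cc(=O)o1 | intermediate
11 | 4-(benzyloxy)-6-[3-(benzyloxy)-2-(dimethoxymethyl)benzyl]-2H-pyran-2-one (not isolated) | COC(OC)c1c(OCc2ccccc2)cccc1Cc1cc(OCc2ccccc2)cc(=O)o1 | intermediate
12 | 2-(benzyloxy)-6-{[4-(benzyloxy)-2-oxo-2H-pyran-6-yl]methyl}benzaldehyde | O=Cc1c(OCc2ccccc2)cccc1Cc1cc(OCc2ccccc2)cc(=O)o1 | intermediate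
13 | acetophenone | CC(=O)c1ccccc1 | starting material
14 | lithium 1-phenylethenolate (not isolated) | [Li]OC(=C)c1ccccc1 | intermediate
15 | lithium 1-[2-(benzyloxy)-6-{[4-(benzyloxy)-2-oxo-2H-pyran-6-yl]methyl}phenyl]-3-oxo-3-phenylpropan-1-olate (racemic; not isolated) | [Li]OC(CC(=O)c1ccccc1)c1c(OCc2ccccc2)cccc1Cc1cc(OCc2ccccc2)cc(=O)o1 | intermediate
16 | rac-(1S,3R,4R)-8-(benzyloxy)-4-[4-(benzyloxy)-2-oxo-2H-pyran-6-yl]-3-phenyl-1,2,3,4-tetrahydronaphthalene-1,3-diol (racemate, one enantiomer drawn) | O[C@H]1C[C@](O)(c2ccccc2)[C@H](c2cc(OCc3ccccc3)cc(=O)o2)c2cccc(OCc3ccccc3)c21 | intermediate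
17 | (3R,4R)-8-(benzyloxy)-4-[4-(benzyloxy)-2-oxo-2H-pyran-6-yl]-3-hydroxy-3-phenyl-3,4-dihydronaphthalen-1(2H)-one | O=C1C[C@](O)(c2ccccc2)[C@H](c2cc(OCc3ccccc3)cc(=O)o2)c2cccc(OCc3ccccc3)c21 | intermediate
18 | (3R,4R)-3,8-dihydroxy-4-(4-hydroxy-2-oxo-2H-pyran-6-yl)-3-phenyl-3,4-dihydronaphthalen-1(2H)-one | O=C1C[C@](O)(c2ccccc2)[C@H](c2cc(O)cc(=O)o2)c2cccc(O)c21 | intermediate
19 | 6-(4,5-dihydroxy-2-phenylnaphthalen-1-yl)-4-hydroxy-2H-pyran-2-one | O=c1cc(O)cc(-c2c(-c3ccccc3)cc(O)c3c(O)cccc23)o1 | intermediate
20 | N,N-dimethylmethyleneiminium iodide | C=[N+](C)C.[I-] | starting material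
21 | (3R,4R)-4-{3-[(dimethylamino)methyl]-4-hydroxy-2-oxo-2H-pyran-6-yl}-3,8-dihydroxy-3-phenyl-3,4-dihydronaphthalen-1(2H)-one (formed as its hydroiodide; not isolated) | O=C1C[C@](O)(c2ccccc2)[C@H](c2cc(O)c(CN(C)C)c(=O)o2)c2cccc(O)c21 | intermediate
22 | wailupemycin I | O=C1C[C@](O)(c2ccccc2)[C@H](c2cc(O)c(Cc3c(O)cc(-c4c(-c5ccccc5)cc(O)c5c(O)cccc45)oc3=O)c(=O)o2)c2cccc(O)c21 | target

**Step count.** Total: 9 steps. Longest linear sequence: 7 steps (4 → 6 → 8 → 12 → 16 → 17 → 18 → 22; steps 2, 3, 4, 5, 6, 7, 9).

**Steps most likely to fail**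

Step 5. The C3–C4 aldol may revert, because the pyrone-stabilised dienolate is a good leaving carbanion, or the ring may close from the other face of the dienolate, so that open-chain adduct or the 3,4-cis diol accumulates. The fallback sets out from 12 and forms the two bonds separately under thermodynamic control. The reaction is quenched after the first aldol addition to isolate rac-3-[2-(benzyloxy)-6-{[4-(benzyloxy)-2-oxo-2H-pyran-6-yl]methyl}phenyl]-3-hydroxy-1-phenylpropan-1-one F1. Dess–Martin oxidation then gives 1-[2-(benzyloxy)-6-{[4-(benzyloxy)-2-oxo-2H-pyran-6-yl]methyl}phenyl]-3-phenylpropane-1,3-dione F2. F2 is cyclised by the biomimetic aldol addition of C4 to the benzoyl carbonyl with catalytic Cs2CO3 in MeOH/THF at 0 °C, a protic medium in which the neutral β-hydroxy ketone is favoured. After removal of the 3,4-cis isomer by chromatography this gives rac-(3R,4R)-8-(benzyloxy)-4-[4-(benzyloxy)-2-oxo-2H-pyran-6-yl]-3-hydroxy-3-phenyl-3,4-dihydronaphthalen-1(2H)-one F3. A 1,3-syn reduction (Et2BOMe, NaBH4, THF/MeOH, −78 °C) brings the material back to the route at 16.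

Step 6. The catalyst may discriminate poorly between the enantiomers at the peri-hindered, hydrogen-bonded C1 carbinol, or slow dehydrogenation may allow base-induced retro-aldol of the ketone. The fallback sets out from 16 and replaces the kinetic resolution by a physical one. Complete Dess–Martin oxidation gives rac-(3R,4R)-8-(benzyloxy)-4-[4-(benzyloxy)-2-oxo-2H-pyran-6-yl]-3-hydroxy-3-phenyl-3,4-dihydronaphthalen-1(2H)-one F4. Preparative chromatography on an amylose tris(3,5-dimethylphenylcarbamate) phase separates the enantiomers, and the route is rejoined at 17. The mirror-image (3S,4S)-8-(benzyloxy)-4-[4-(benzyloxy)-2-oxo-2H-pyran-6-yl]-3-hydroxy-3-phenyl-3,4-dihydronaphthalen-1(2H)-one F5 obtained beside it is converted under the conditions of step 8 into 19, since these erase both stereocentres. All of 17 can then go into step 7.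

Step 4. The zinc dienolate may be arylated at a ring carbon, the more acidic product methylene may be arylated twice, or transmetalation with the ortho-substituted bromide may be slow. The fallback sets out from 3 and uses a neutral, isolable tin reagent. Lithiation with LiN(i-Pr)2 and quenching with Bu3SnCl gives 4-(benzyloxy)-6-[(tributylstannyl)methyl]-2H-pyran-2-one F6. Stille coupling of F6 with the free aldehyde 6 (Pd(PPh3)4, CuI, DMF, 80 °C), which tolerates the formyl group and makes the acetal unnecessary, comes back to the route at 12.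

**Further compounds**
F1 | step 5 | rac-3-[2-(benzyloxy)-6-{[4-(benzyloxy)-2-oxo-2H-pyran-6-yl]methyl}phenyl]-3-hydroxy-1-phenylpropan-1-one | O=C(CC(O)c1c(OCc2ccccc2)cccc1Cc1cc(OCc2ccccc2)cc(=O)o1)c1ccccc1
F2 | step 5 | 1-[2-(benzyloxy)-6-{[4-(benzyloxy)-2-oxo-2H-pyran-6-yl]methyl}phenyl]-3-phenylpropane-1,3-dione | O=C(CC(=O)c1ccccc1)c1c(OCc2ccccc2)cccc1Cc1cc(OCc2ccccc2)cc(=O)o1
F3 | step 5 | rac-(3R,4R)-8-(benzyloxy)-4-[4-(benzyloxy)-2-oxo-2H-pyran-6-yl]-3-hydroxy-3-phenyl-3,4-dihydronaphthalen-1(2H)-one (racemate, one enantiomer drawn) | O=C1C[C@](O)(c2ccccc2)[C@H](c2cc(OCc3ccccc3)cc(=O)o2)c2cccc(OCc3ccccc3)c21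
F4 | step 6 | rac-(3R,4R)-8-(benzyloxy)-4-[4-(benzyloxy)-2-oxo-2H-pyran-6-yl]-3-hydroxy-3-phenyl-3,4-dihydronaphthalen-1(2H)-one (racemate, one enantiomer drawn) | O=C1C[C@](O)(c2ccccc2)[C@H](c2cc(OCc3ccccc3)cc(=O)o2)c2cccc(OCc3ccccc3)c21
F5 | step 6 | (3S,4S)-8-(benzyloxy)-4-[4-(benzyloxy)-2-oxo-2H-pyran-6-yl]-3-hydroxy-3-phenyl-3,4-dihydronaphthalen-1(2H)-one | O=C1C[C@@](O)(c2ccccc2)[C@@H](c2cc(OCc3ccccc3)cc(=O)o2)c2cccc(OCc3ccccc3)c21
F6 | step 4 | 4-(benzyloxy)-6-[(tributylstannyl)methyl]-2H-pyran-2-one | CCCC[Sn](CCCC)(CCCC)Cc1cc(OCc2ccccc2)cc(=O)o1
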